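The solid partner must dissolve and become second intermediate before any substrate can become target, so we compare what the same charge gives at four temperatures.

    fresh partner → second intermediate (k1 = 0.021 s⁻¹, Ea1 = 74.0 kJ mol⁻¹)
    substrate → decomposition product (k2 = 8.9 × 10⁻⁵ s⁻¹, Ea2 = 99.0 kJ mol⁻¹)
    substrate ⇌ open intermediate (K3 = 3.3, k3 = 0.042 s⁻¹, Ea3 = 74.0 kJ mol⁻¹, ΔH3 = −47.0 kJ mol⁻¹)
    solid partner ⇌ fresh partner, rate k4*(cs4 - [fresh partner]) while solid is left; crystals form when [fresh partner] > cs4 (cs4 = 0.21 M, k4 = 0.026 s⁻¹)
    open intermediate + second intermediate → target (k5 = 0.065 M⁻¹ s⁻¹, Ea5 = 40.0 kJ mol⁻¹)
    (constants at 25 °C)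

| setting | ochre | green | amber | teal |
|---|---|---|---|---|
| substrate | 0.31 M | 0.31 M | 0.31 M | 0.31 M |
| solid partner | 0.294 M | 0.294 M | 0.294 M | 0.294 M |
| temperature | 55 °C | 25 °C | 115 °C | 85 °C |
| time | 2.0 min | 2.0 min | 2.0 min | 2.0 min |

- solid partner is a solid; its amount is given per volume of the solution
- constants are those at 25 °C; use the activation energies and enthalpies for any other temperature
- at the start none of the solid partner is in solution

* the flask with the highest amount of target, in percent of the substrate charged ("all alike" if they lie within 1.5 percentage points) (ochre / green / amber / teal / all alike)
* final target, as a percentage of the substrate charged, in ochre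
* final target, as a percentage of the substrate charged, in green
* final target, as a percentage of the substrate charged, in amber
* final target, as a percentage of the substrate charged, in teal

We build amber up one process at a time, with every constant carried to 115 °C. Dissolution is given no activation energy, so solid enters at the feed F, the dissolution coefficient times the solubility, which is 0.00546 M s⁻¹ while the solution is still nearly free of fresh partner. In amber, fresh partner reacts at 21.3 s⁻¹, far faster than the dissolution coefficient, so second intermediate grows as F·t while solid is left.

In amber, substrate decomposes at 0.935 s⁻¹ and opens at 42.6 s⁻¹, far faster. We therefore treat substrate and open intermediate as one pool in fast pre-equilibrium. Its equilibrium constant K is 0.0407, so the open share f, which is K over one plus K, comes to 0.0391.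

With coupling as the main step, its constant in amber is 2.74 M⁻¹ s⁻¹. Writing a for that constant times f times F, the coupling time is the square root of two over a, 58.5 s. Taken alone, coupling would stop at the charge ratio, 94.8%.

Decomposition comes next. The pool in amber now decays at λ, the decomposition constant over one plus K, which is 0.899 s⁻¹, so its lifetime of 1.11 s is far shorter than the coupling time. Integrating a·t against that decay gives a over λ squared, which for amber is 0.0724%. We call this the arrival yield Y, the share of the pool coupled before it decays, and the substrate charge cancels from it.

Coupling also drains the pool, so we go round once more. Target forms on average two lifetimes in, so λ gains twice a/λ. Amber stays at 0.0722%.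

Teal has K of 0.138, λ of 0.0629 s⁻¹ and a coupling time of 55.8 s. Scaling amber's Y by the squares of the two ratios, teal's Y is 16.2%, and it falls to 9.24% on the second round.

In ochre, with K of 0.583, Y is 122 as a plain ratio, and in green it is 6.36 × 10⁵. Both lie far above one, so the pool outlasts the coupling there, Y is no yield, and our reckoning does not rank those two.

The forecast names ochre, with 65% for ochre (58% to 71%), 36% for green (31% to 41%), 0.07% for amber (0.04% to 0.12%) and 13% for teal (10% to 16%), the hot flasks “losing the substrate to decomposition before much partner is available”. Its teal figure stands above ours.

The simulation puts ochre first, with 64.9% in ochre, 32.1% in green, 0.0687% in amber and 10.2% in teal, against our first-round 0.0724% and second-round 0.0722% for amber and our second-round 9.24% for teal. The neighbour is amber run at 90 °C, where K is 0.111, λ is 0.102 s⁻¹ and the coupling time is 56.1 s. Scaled from amber's Y, the neighbour's Y reads 6.13% on the first round and 4.86% on the second, and the run gives 4.75%.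

The numbers of this flask are invented; what happens was integrated by code.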